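**Plan**
Retrosynthesis: the O-methyl, O-ethyl and O-silyl bonds and the ring B C–Br bond are cut first. Ring B is then opened at C1'–C2' and C5'–C6' (with C2'–C3' as the bond made on ring closure) into a siloxyalkyne and a four-carbon cyclobutenone. The siloxyalkyne is cut at its C(sp)–O bond and at the benzylic CH2–C(sp) bond.
Enabling feature: ring B (C1' carrying the CH2 bridge, oxygen on C2', C4' and C6', H on C3', Br on C5') is a phloroglucinol whose carbon substituent lies between two oxygens. A vinylketene/ynol ether benzannulation delivers exactly this 2-alkyl-1,3,5-trioxygenated pattern.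
Forward: ring A comes from 5-bromovanillin (bromination, methylation, reduction, bromide formation). The three-carbon chain is joined by benzylic alkynylation and oxidised to the silyl ynol ether. Ring B is then built by the benzannulation, and monobromination and dealkylation finish the synthesis.
Stereochemistry: the target has no stereocentre and no configured double bond, so nothing has to be controlled.

Key step: step 7

Assumption: ring B is numbered from the carbon bearing the CH2 bridge (C1'); because C3' and C5' become equivalent once the three ring B oxygens are free, bromination at either position leads to the same target.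

Step 1
Reactants: 1 5-bromovanillin
Product: 2 2,3-dibromo-4-hydroxy-5-methoxybenzaldehyde
Conditions: Br2 (1.1 equiv), Fe powder (5 mol %), AcOH, rt → 50 °C
Reagents that add atoms: bromine, BrBr
Why: Electrophilic aromatic bromination (FeBr3 formed from Fe and Br2) should enter the free position para to the methoxy group, between the aldehyde and the existing bromine, since the sites ortho and para to the phenol are occupied; this is the established outcome for 5-bromovanillin.

Step 2
Reactants: 2 2,3-dibromo-4-hydroxy-5-methoxybenzaldehyde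
Product: 3 2,3-dibromo-4,5-dimethoxybenzaldehyde
Conditions: MeI, K2CO3, DMF, rt
Reagents that add atoms: iodomethane, CI
Why: Williamson O-methylation of the acidic, flanked phenol, which K2CO3 deprotonates readily and the small electrophile MeI can reach.

Step 3
Reactants: 3 2,3-dibromo-4,5-dimethoxybenzaldehyde
Product: 4 (2,3-dibromo-4,5-dimethoxyphenyl)methanol
Conditions: NaBH4, MeOH/THF, 0 °C
Reagents that add atoms: none
Why: Borohydride reduction of the aryl aldehyde to the benzylic alcohol, which leaves aryl bromides and aryl ethers untouched.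

Step 4
Reactants: 4 (2,3-dibromo-4,5-dimethoxyphenyl)methanol
Product: 5 2,3-dibromo-4,5-dimethoxybenzyl bromide
Conditions: PBr3, CH2Cl2, 0 °C → rt
Reagents that add atoms: phosphorus tribromide, BrP(Br)Br
Why: Standard conversion of a benzylic alcohol into the bromide by PBr3 (SN2 displacement of the bromophosphite by bromide).

Step 5
Reactants: 5 2,3-dibromo-4,5-dimethoxybenzyl bromide; 6 ethynylmagnesium bromide (3 equiv, THF solution)
Product: 7 2,3-dibromo-4,5-dimethoxy-1-(prop-2-yn-1-yl)benzene
Conditions: CuBr·SMe2 (10 mol %), THF, 0 → 50 °C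
Reagents that add atoms: none
Why: Copper-catalysed substitution of a benzylic bromide by an alkynyl Grignard reagent is a standard entry to 3-arylprop-1-ynes; the alkynyl Grignard is too weak a base and metalating agent to touch the aryl bromides, and its excess suppresses a second benzylation.

Step 6
Reactants: 7 2,3-dibromo-4,5-dimethoxy-1-(prop-2-yn-1-yl)benzene
Product: 10 {[3-(2,3-dibromo-4,5-dimethoxyphenyl)prop-1-yn-1-yl]oxy}triisopropylsilane, via lithium acetylide 8 (not isolated), via lithium ynolate 9 (not isolated)
Conditions: LiN(SiMe3)2 (2.1 equiv), THF, −78 °C; t-BuOOH (1.0 equiv, gives LiOOt-Bu), −78 → 0 °C; then i-Pr3SiOTf, −78 → 0 °C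
Reagents that add atoms: tert-butyl hydroperoxide, CC(C)(C)OO; triisopropylsilyl trifluoromethanesulfonate, CC(C)[Si](OS(=O)(=O)C(F)(F)F)(C(C)C)C(C)C
Why: Electrophilic oxygenation of a lithium acetylide by lithium tert-butyl peroxide gives the lithium ynolate, which the silyl triflate traps on oxygen, the standard preparation of triisopropylsiloxyalkynes; the amide base avoids the bromine–lithium exchange that an alkyllithium would cause.

Step 7
Reactants: 10 {[3-(2,3-dibromo-4,5-dimethoxyphenyl)prop-1-yn-1-yl]oxy}triisopropylsilane; 11 3-ethoxycyclobut-2-en-1-one (1.2 equiv, added in portions)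
Product: 16 2-(2,3-dibromo-4,5-dimethoxybenzyl)-5-ethoxy-3-(triisopropylsilyloxy)phenol, via ethoxyvinylketene 12 (not isolated), via vinylcyclobutenone adduct 13 (not isolated), via dienylketene 14 (not isolated), via cyclohexadienone tautomer 15 (not isolated)
Conditions: toluene (0.5 M), 80 → 110 °C, sealed tube
Reagents that add atoms: none
Why: Heating opens 11 by four-electron electrocyclic cleavage to the ethoxyvinylketene 12, which adds across the electron-rich triple bond of 10 in a (2+2) cycloaddition to give 13; four-electron opening of 13 gives the dienylketene 14, six-electron electrocyclisation gives 15, and tautomerisation gives phenol 16 with every atom of both partners retained. The closest known reaction is the Danheiser benzannulation of cyclobutenones with triisopropylsiloxyalkynes to resorcinol monosilyl ethers, in which 3-oxygenated cyclobutenones are known to take part. Ring B is closed by the six-electron disrotatory electrocyclisation that joins the ketene carbon (C2') to the terminal CH2 (C3'), after the intermolecular (2+2) step has made C1'–C2' and C5'–C6'; the four-membered ring of 13 is only transient. No stereocentre survives, the single sp3 centre of 13 being erased on ring opening. The selectivity needed is regiochemical: the benzyl-bearing alkyne carbon, the nucleophilic terminus of the ynol ether, must bond to the electrophilic ketene carbonyl carbon, and this polarity match places the CH2 bridge between the new hydroxyl and the silyloxy group with the ethoxy group para to it. The bulky triisopropylsilyl group suppresses the silyl shift to a silylketene at this temperature, and the aryl bromides and methyl ethers of ring A are inert to neutral heating.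

Step 8
Reactants: 16 2-(2,3-dibromo-4,5-dimethoxybenzyl)-5-ethoxy-3-(triisopropylsilyloxy)phenol
Product: 17 2-bromo-6-(2,3-dibromo-4,5-dimethoxybenzyl)-3-ethoxy-5-(triisopropylsilyloxy)phenol
Conditions: NBS (1.0 equiv), CH2Cl2, −78 → −40 °C, dark
Reagents that add atoms: N-bromosuccinimide, O=C1CCC(=O)N1Br
Why: Electrophilic aromatic bromination of the free-phenol ring B, by far the most electron-rich ring, with one equivalent of NBS at low temperature should stop at the monobromide and favour the position remote from the bulky silyl ether; attack at the other free position would give a regioisomer that converges with 17 at compound 18.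

Step 9
Reactants: 17 2-bromo-6-(2,3-dibromo-4,5-dimethoxybenzyl)-3-ethoxy-5-(triisopropylsilyloxy)phenol
Product: 18 4-bromo-2-(2,3-dibromo-4,5-dimethoxybenzyl)-5-ethoxybenzene-1,3-diol
Conditions: Bu4NF, AcOH, THF, 0 °C
Reagents that add atoms: none
Why: Fluoride-induced cleavage of the aryl silyl ether, driven by Si–F bond formation and buffered with acetic acid so that the bromoresorcinol does not stand as its oxidisable phenoxide.

Step 10
Reactants: 18 4-bromo-2-(2,3-dibromo-4,5-dimethoxybenzyl)-5-ethoxybenzene-1,3-diol
Product: 19 vidalol A, 2-bromo-4-(2,3-dibromo-4,5-dihydroxybenzyl)benzene-1,3,5-triol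
Conditions: BBr3 (8 equiv), CH2Cl2, −78 °C → rt; H2O quench
Reagents that add atoms: none
Why: Lewis acid-mediated cleavage of the two aryl methyl ethers and the aryl ethyl ether by BBr3 (bromide attack on the O-alkyl carbon of the borane-complexed ether) is the usual last step for polybrominated phenols and leaves aryl C–Br bonds intact.

**Compound list**
1 | 5-bromovanillin (3-bromo-4-hydroxy-5-methoxybenzaldehyde) | COc1cc(C=O)cc(Br)c1O | starting material
2 | 2,3-dibromo-4-hydroxy-5-methoxybenzaldehyde | COc1cc(C=O)c(Br)c(Br)c1O | intermediate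
3 | 2,3-dibromo-4,5-dimethoxybenzaldehyde | COc1cc(C=O)c(Br)c(Br)c1OC | intermediate
4 | (2,3-dibromo-4,5-dimethoxyphenyl)methanol | COc1cc(CO)c(Br)c(Br)c1OC | intermediate
5 | 2,3-dibromo-4,5-dimethoxybenzyl bromide | COc1cc(CBr)c(Br)c(Br)c1OC | intermediate
6 | ethynylmagnesium bromide | C#C[Mg]Br | starting material
7 | 2,3-dibromo-4,5-dimethoxy-1-(prop-2-yn-1-yl)benzene | COc1cc(CC#C)c(Br)c(Br)c1OC | intermediate
8 | [3-(2,3-dibromo-4,5-dimethoxyphenyl)prop-1-yn-1-yl]lithium (lithium acetylide) | COc1cc(CC#C[Li])c(Br)c(Br)c1OC | intermediate (not isolated)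
9 | lithium 3-(2,3-dibromo-4,5-dimethoxyphenyl)prop-1-yn-1-olate (lithium ynolate) | COc1cc(CC#CO[Li])c(Br)c(Br)c1OC | intermediate (not isolated)
10 | {[3-(2,3-dibromo-4,5-dimethoxyphenyl)prop-1-yn-1-yl]oxy}triisopropylsilane | COc1cc(CC#CO[Si](C(C)C)(C(C)C)C(C)C)c(Br)c(Br)c1OC | intermediate
11 | 3-ethoxycyclobut-2-en-1-one | CCOC1=CC(=O)C1 | starting material
12 | 3-ethoxybuta-1,3-dien-1-one (ethoxyvinylketene) | CCOC(=C)C=C=O | intermediate (not isolated)
13 | 2-(2,3-dibromo-4,5-dimethoxybenzyl)-4-(1-ethoxyethenyl)-3-(triisopropylsilyloxy)cyclobut-2-en-1-one (racemic) | CCOC(=C)C1C(=O)C(Cc2cc(OC)c(OC)c(Br)c2Br)=C1O[Si](C(C)C)(C(C)C)C(C)C | intermediate (not isolated)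
14 | 2-(2,3-dibromo-4,5-dimethoxybenzyl)-5-ethoxy-3-(triisopropylsilyloxy)hexa-1,3,5-trien-1-one (dienylketene, ketene carbon and ethoxyvinyl group cis) | O=C=C(Cc1cc(OC)c(OC)c(Br)c1Br)/C(O[Si](C(C)C)(C(C)C)C(C)C)=C\C(=C)OCC | intermediate (not isolated)
15 | 2-(2,3-dibromo-4,5-dimethoxybenzyl)-5-ethoxy-3-(triisopropylsilyloxy)cyclohexa-2,4-dien-1-one | O=C1CC(OCC)=CC(O[Si](C(C)C)(C(C)C)C(C)C)=C1Cc1cc(OC)c(OC)c(Br)c1Br | intermediate (not isolated)
16 | 2-(2,3-dibromo-4,5-dimethoxybenzyl)-5-ethoxy-3-(triisopropylsilyloxy)phenol | CCOc1cc(O)c(Cc2cc(OC)c(OC)c(Br)c2Br)c(O[Si](C(C)C)(C(C)C)C(C)C)c1 | intermediate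
17 | 2-bromo-6-(2,3-dibromo-4,5-dimethoxybenzyl)-3-ethoxy-5-(triisopropylsilyloxy)phenol | CCOc1cc(O[Si](C(C)C)(C(C)C)C(C)C)c(Cc2cc(OC)c(OC)c(Br)c2Br)c(O)c1Br | intermediate
18 | 4-bromo-2-(2,3-dibromo-4,5-dimethoxybenzyl)-5-ethoxybenzene-1,3-diol | CCOc1cc(O)c(Cc2cc(OC)c(OC)c(Br)c2Br)c(O)c1Br | intermediate
19 | vidalol A, 2-bromo-4-(2,3-dibromo-4,5-dihydroxybenzyl)benzene-1,3,5-triol | Oc1cc(Cc2c(O)cc(O)c(Br)c2O)c(Br)c(Br)c1O | target

**Totals**
Total step count: 10. Longest linear sequence: 10 steps (1 → 19); compounds 6 and 11 are bought.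

**Steps most likely to fail**

Step 7. The donor-stabilised cyclobutenone may open slowly, so that the vinylketene dimerises or oligomerises, or acylates the product phenol, before it meets the ynol ether. The fallback gives up building ring B and brings it in intact; it sets out from bromide 5 and comes back to the route at target 19. Friedel–Crafts benzylation of 1,3,5-trimethoxybenzene (3 equiv) with 5 (ZnCl2, CH2Cl2, rt) should give 2-(2,3-dibromo-4,5-dimethoxybenzyl)-1,3,5-trimethoxybenzene F1 as a single regioisomer. One equivalent of NBS (MeCN, 0 °C) should brominate one of the two equivalent ring B positions to give 2-bromo-4-(2,3-dibromo-4,5-dimethoxybenzyl)-1,3,5-trimethoxybenzene F2, ring A being far less electron-rich. BBr3 (CH2Cl2, −78 °C → rt) then cleaves all five methyl ethers to give 19.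

Step 6. Competing deprotonation at the doubly activated benzylic/propargylic CH2 may isomerise the alkyne to an allene or internal alkyne, or oxygen transfer from the peroxide may be incomplete. The fallback installs the alkynyl oxygen before the benzylic bond, so no 3-arylprop-1-yne is made; it sets out from bromide 5 and comes back at target 19. Lithium ethoxyacetylide (ethoxyacetylene in slight excess, n-BuLi, THF, −78 °C) is alkylated with 5 in THF/DMPU to give 2,3-dibromo-1-(3-ethoxyprop-2-yn-1-yl)-4,5-dimethoxybenzene F3. Heating F3 with cyclobutenone 11 (toluene, 80 °C), the alkoxyalkyne version of the same benzannulation, should give 2-(2,3-dibromo-4,5-dimethoxybenzyl)-3,5-diethoxyphenol F4. NBS (1 equiv, CH2Cl2, −78 °C) should give 2-bromo-6-(2,3-dibromo-4,5-dimethoxybenzyl)-3,5-diethoxyphenol F5, either free position serving equally. BBr3 then cleaves the four ethers to give 19.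

Step 8. The very electron-rich phenol may be brominated twice or oxidised, leaving a mixture of unreacted, mono- and dibrominated material. The fallback tempers the ring before bromination; it sets out from phenol 16 and comes back at bromide 17. Acetylation (Ac2O, pyridine, DMAP cat., CH2Cl2) gives 2-(2,3-dibromo-4,5-dimethoxybenzyl)-5-ethoxy-3-(triisopropylsilyloxy)phenyl acetate F6. With the phenol masked as an ester, NBS (1 equiv, MeCN, 0 °C) should stop at the monobromide 2-bromo-6-(2,3-dibromo-4,5-dimethoxybenzyl)-3-ethoxy-5-(triisopropylsilyloxy)phenyl acetate F7. Brief methanolysis (K2CO3, MeOH, 0 °C) removes the acetate and returns 17; any material that also loses the silyl group is already 18.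

**Further compounds**
F1 | step 7 | 2-(2,3-dibromo-4,5-dimethoxybenzyl)-1,3,5-trimethoxybenzene | COc1cc(OC)c(Cc2cc(OC)c(OC)c(Br)c2Br)c(OC)c1
F2 | step 7 | 2-bromo-4-(2,3-dibromo-4,5-dimethoxybenzyl)-1,3,5-trimethoxybenzene | COc1cc(OC)c(Cc2cc(OC)c(OC)c(Br)c2Br)c(OC)c1Br
F3 | step 6 | 2,3-dibromo-1-(3-ethoxyprop-2-yn-1-yl)-4,5-dimethoxybenzene | CCOC#CCc1cc(OC)c(OC)c(Br)c1Br
F4 | step 6 | 2-(2,3-dibromo-4,5-dimethoxybenzyl)-3,5-diethoxyphenol | CCOc1cc(O)c(Cc2cc(OC)c(OC)c(Br)c2Br)c(OCC)c1
F5 | step 6 | 2-bromo-6-(2,3-dibromo-4,5-dimethoxybenzyl)-3,5-diethoxyphenol | CCOc1cc(OCC)c(Cc2cc(OC)c(OC)c(Br)c2Br)c(O)c1Br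
F6 | step 8 | 2-(2,3-dibromo-4,5-dimethoxybenzyl)-5-ethoxy-3-(triisopropylsilyloxy)phenyl acetate | CCOc1cc(OC(C)=O)c(Cc2cc(OC)c(OC)c(Br)c2Br)c(O[Si](C(C)C)(C(C)C)C(C)C)c1
F7 | step 8 | 2-bromo-6-(2,3-dibromo-4,5-dimethoxybenzyl)-3-ethoxy-5-(triisopropylsilyloxy)phenyl acetate | CCOc1cc(O[Si](C(C)C)(C(C)C)C(C)C)c(Cc2cc(OC)c(OC)c(Br)c2Br)c(OC(C)=O)c1Br
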